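## Structural features

Compound 31 is a germacrane: a ten-membered carbocycle (C1–C10) with an E-trisubstituted C1=C10 alkene (methyl C14 on C10), a trans C4–C5 epoxide (methyl C15 on the quaternary C4), a free hydroxyl on C6, an isopropyl group on C7 and a 3-hydroxy-4-methoxybenzoate (isovanillate) on the C8 oxygen. Five stereocentres stand in an unbroken row, C4, C5, C6, C7 and C8, all R in 31; the oxirane oxygen at C5 and the C6 hydroxyl are anti (erythro), and on the ring the C7 isopropyl group is trans to both neighbouring oxygens. The epoxide faces the C1=C10 alkene across the ring, so any acid invites transannular cyclisation to a bicyclic skeleton. The aryl ester can be cleaved, or can migrate to the C6 hydroxyl, under base, and the phenol is free. The real difficulty is to close a strained ten-membered ring while holding the E alkene and fixing four contiguous stereocentres on a flexible ring, where late substrate control is unreliable. The feature used is the C7–C8 pair: with the isopropyl group read as a reduced isopropenyl group, oxygen-bearing C8 next to C7 with its three-carbon branch (C11–C13) is an anti homoallylic alcohol. That is the signature of a γ-selective 2-methylallyl-metal addition to a C8 aldehyde, and the bond formed can be the ring-closing bond. The E alkene and the trans epoxide map onto the carbon chain of geraniol (C6, C5, C4, C3, C2, C1, C10, C9), so both geometries are bought in.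

## Logic of the disconnections

31 ⇒ 30 ⇒ 25 + 28. The C8–O acyl bond and the two O–Si bonds are cut first. The ester is the most labile group and is kept out of all organometallic steps; the aromatic part separates as 28. The forward steps must acylate a hindered secondary alcohol without acid, and must remove both silyl groups with buffered fluoride so that neither acyl migration to O6 nor epoxide opening occurs.

25 ⇒ 24. The isopropyl group is traced back to an isopropenyl group (C11=C12). This uncovers the homoallylic alcohol. The forward hydrogenation must reduce a 1,1-disubstituted alkene and leave the trisubstituted ring alkene and the epoxide.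

24 ⇒ 22 (through 23). The C7–C8 ring bond is cut. It lies between two stereocentres, and cutting it opens the ring to a chain whose three remaining stereocentres (C4, C5, C6) are contiguous and accessible by reagent or chelation control. The forward step must be γ-selective, anti-selective at C7/C8, face-selective with respect to C6, and faster than oligomerisation; it must tolerate the epoxide and must not expel the C6 oxygen. For this reason 22 carries a bromide as the leaving group, a bulky non-chelating silyl ether of poor leaving-group ability at C6, and an aldehyde that is set free only in the last step before ring closure.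

22 ⇒ 21 ⇒ 20 ⇒ 19 ⇒ 18. The C8 aldehyde is masked as a dithioacetal, the C12 bromide is traced to a primary alcohol, and the two hydroxyls are told apart as a primary triethylsilyl ether and a secondary tert-butyldimethylsilyl ether. The β,γ-unsaturated aldehyde and the allylic bromide are too reactive to be carried. The forward steps need a clean primary-over-secondary desilylation and an unmasking of the aldehyde that spares the bromide and the epoxide and does not move the alkene into conjugation.

18 ⇒ 17 ⇒ 16 ⇒ 10 + 14 (through 15). The C6–C7 bond is cut between the epoxy aldehyde and a four-carbon alkenyl unit (C7, C11, C12, C13). This is the convergent junction. Direct addition cannot be relied on to set C6, so the carbinol is re-formed from the ketone by hydride delivery to a zinc chelate of the carbonyl and oxirane oxygens, which must give the anti epoxy alcohol.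

14 ⇒ 13 ⇒ 11 (through 12). The C11–C13 bond and the C7–I bond are cut across an alkyne. A syn carbometalation must place the methyl group on the internal carbon and fix the E geometry.

10 ⇒ 9 ⇒ 8 ⇒ 5 + 6 (through 7). The C8–C9 bond is cut; C8 arrives as an acyl-anion equivalent. Alkylation at the allylic bromide must be faster than attack on the epoxide, and the later C6 oxidation must spare sulfur.

5 ⇒ 4 ⇒ 3 ⇒ 2 ⇒ 1. The C9 bromide is traced to an allylic C–H oxidation at the E-methyl group, and the C4–C5 epoxide to an asymmetric epoxidation of the allylic alcohol. This sets C4 and C5 by reagent control on the simplest substrate. The epoxidation must precede the introduction of sulfur, which the oxidant would attack, and the hydroxyl must be masked during the C9 chemistry.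

28 ⇒ 26 (through 27). The phenol O–Si bond is cut. The phenol is masked with the same silyl group as O6, so that one fluoride step finishes the synthesis.

## Other disconnections considered

Alternative 1: The cut is the C2–C3 ring bond, with C5–C10 reconnected, so that the macrocycle is traced to the cyclohexanol A1. A1 carries a vinyl group on the carbinol carbon (future C10, C1, C2) and a trans isopropenyl group on the neighbouring carbon (future C5, C4, C3), beside the C6 p-methoxybenzyl ether, the C7 isopropyl group and the C8 silyl ether; it is taken here as the diastereomer with all these groups equatorial. In the forward sense KH with 18-crown-6 forms the alkoxide, the anionic oxy-Cope shift expands the six-membered ring, and PhNTf2 traps the ten-membered enolate as the C10 enol triflate A2.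
- In its favour: the ring forms in a unimolecular pericyclic step without high dilution; the chair transition state should turn the trans arrangement into both E ring alkenes; C6, C7 and C8 are set on a conformationally defined six-membered ring; the isopropyl group is present from the start, so no selective hydrogenation is needed. On these points it is the better plan.
- Against it: A1 holds five stereocentres on one ring and needs a long preparation. After the expansion, C14 must be attached by cross-coupling at a strained enol triflate, the benzyl ether removed, and the epoxide introduced by hydroxyl-directed epoxidation of a flexible E,E-cyclodecadiene. Such dienes are prone to Cope rearrangement and transannular cyclisation, and the epoxide face would rest on conformation alone.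
- Comparison: alkene geometry is equal (the chosen plan buys it with 1). The chosen plan is better at the epoxide, which it sets by reagent control before the ring exists. It is also shorter after ring closure (four steps against about five) and has a simpler precursor.

Alternative 2: The cut is the C5–C6 bond, giving the acyclic iodo aldehyde A3 with an E alkenyl iodide at C5 and an aldehyde at C6 that is α-branched at C7. In the forward sense CrCl2 (divalent chromium) with catalytic NiCl2 (divalent nickel) converts the iodide into an alkenylchromium (trivalent chromium) that adds to the aldehyde and closes the ring as the allylic alcohol A4.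
- In its favour: this ring closure is mild and chemoselective; the alkenylmetal keeps the 4E geometry; there is no leaving group β to the organometal, which makes it better than the chosen plan on that point; A3 has only two stereocentres; the allylic alcohol is placed for a directed epoxidation.
- Against it: only one stereocentre is made, and the closure is expected to favour the C6 epimer (A4 is the 6-epi alcohol), so an inversion on a hindered ring alcohol would follow. The aldehyde can epimerise at C7. The epoxide comes last, under substrate control, beside the 1(10)-alkene.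
- Comparison: the mechanism is equal (chromium-mediated carbonyl addition at high dilution in both). The chosen plan forms two stereocentres in the wanted sense in the ring-closing step and needs no correction afterwards, so it is shorter by the inversion and epoxidation steps.

Alternative 3: The cut is the C6–C7 bond, with C6 reconnected through oxygen to C12, which gives the thirteen-membered diallylic ether A5 (all three alkenes E, C8 silyl ether as the only stereocentre). In the forward sense n-BuLi removes a proton from C6, and the [2,3]-Wittig shift forms C6–C7, breaks C12–O and contracts the ring to the trienol A6.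
- In its favour: C6, C7 and the isopropenyl group arise in one step; an E allyl ether normally gives the anti arrangement needed; the precursor has one stereocentre against three in 22, which is better; the ten-membered ring is reached by contraction of an ether that is closed by an easy etherification, which is equal to or better than a direct carbon–carbon macrocyclisation.
- Against it: C6 and C12 are both allylic and α to oxygen, so deprotonation at the wrong site and the competing [1,2]-shift are real risks. Induction from the remote C8 centre through a macrocyclic transition state is hard to predict. The epoxide must again be introduced afterwards, by a directed epoxidation in the presence of three alkenes.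
- Comparison: the endgame is equal (hydrogenation, acylation, deprotection) apart from the extra epoxidation. The chosen plan is more secure in regiochemistry and in the origin of every stereocentre.

Key step: step 17

Remark: germacrane numbering is used for all intermediates (C12 carries the leaving group; C13, C14 and C15 are the methyl groups on C11, C10 and C4).

Assumption: the (4R,5R) epoxide of 31 maps onto (2R,3R)-2,3-epoxygeraniol, so step 1 uses the D-(−)-tartrate; the L-(+)-ester would lead into the enantiomeric series.

Remark: 22 and 24 have the spatial arrangement of 31 at every shared stereocentre. The descriptor of C7 is S in 24, 25 and 30 and R in 31 only because the CIP ranking of C6 and C8 changes with their oxygen substituents.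

## Route

Step 1
Reactants: 1 geraniol
Product: 2 (2R,3R)-2,3-epoxygeraniol
Conditions: Ti(OiPr)4 (cat.), D-(−)-diethyl tartrate (cat.), t-BuOOH, 4 Å MS, CH2Cl2, −20 °C
Reagents that add atoms: tert-butyl hydroperoxide, CC(C)(C)OO
Why: Sharpless asymmetric epoxidation; only the allylic-alcohol alkene reacts, the titanium–D-(−)-tartrate complex gives the (2R,3R) epoxide and so sets C4 and C5 by reagent control, and the E geometry of 1 becomes the trans epoxide.

Step 2
Reactants: 2 (2R,3R)-2,3-epoxygeraniol
Product: 3 tert-butyl(dimethyl){[(2R,3R)-3-methyl-3-(4-methylpent-3-en-1-yl)oxiran-2-yl]methoxy}silane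
Conditions: TBSCl, imidazole, DMF, 0 °C to rt
Reagents that add atoms: tert-butyldimethylsilyl chloride, CC(C)(C)[Si](C)(C)Cl
Why: Imidazole-promoted silylation of a primary alcohol; it masks the C6 hydroxyl through the oxidation, bromination and carbanion steps.

Step 3
Reactants: 3 tert-butyl(dimethyl){[(2R,3R)-3-methyl-3-(4-methylpent-3-en-1-yl)oxiran-2-yl]methoxy}silane
Product: 4 (2E)-5-[(2R,3R)-3-{[tert-butyl(dimethyl)silyl]oxymethyl}-2-methyloxiran-2-yl]-2-methylpent-2-en-1-ol
Conditions: SeO2 (cat.), t-BuOOH, CH2Cl2, rt, stopped at partial conversion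
Reagents that add atoms: tert-butyl hydroperoxide, CC(C)(C)OO (oxygen passed on through SeO2, O=[Se]=O)
Why: SeO2-catalysed allylic oxidation (ene reaction, then [2,3]-sigmatropic shift) attacks the only remaining alkene at the methyl group trans to the chain with retention of the E geometry; no acid additive is used, for the sake of the epoxide.

Step 4
Reactants: 4 (2E)-5-[(2R,3R)-3-{[tert-butyl(dimethyl)silyl]oxymethyl}-2-methyloxiran-2-yl]-2-methylpent-2-en-1-ol
Product: 5 {[(2R,3R)-3-[(3E)-5-bromo-4-methylpent-3-en-1-yl]-3-methyloxiran-2-yl]methoxy}(tert-butyl)dimethylsilane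
Conditions: CBr4, PPh3, CH2Cl2, 0 °C
Reagents that add atoms: carbon tetrabromide, BrC(Br)(Br)Br
Why: Appel reaction; bromide displaces the alkoxyphosphonium group at the primary allylic carbon under neutral conditions that leave the epoxide and the silyl ether alone.

Step 5
Reactants: 5 {[(2R,3R)-3-[(3E)-5-bromo-4-methylpent-3-en-1-yl]-3-methyloxiran-2-yl]methoxy}(tert-butyl)dimethylsilane; 6 1,3-dithiane
Product: 8 2-[(2E)-5-[(2R,3R)-3-{[tert-butyl(dimethyl)silyl]oxymethyl}-2-methyloxiran-2-yl]-2-methylpent-2-en-1-yl]-1,3-dithiane, via 2-lithio-1,3-dithiane 7 (not isolated)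
Conditions: 6, n-BuLi, THF, −30 °C; then 5, −78 °C
Reagents that add atoms: none
Why: Alkylation of a dithiane anion (acyl-anion equivalent) by a primary allylic bromide is fast at −78 °C, where the trisubstituted epoxide is not opened; C8 enters at the aldehyde oxidation level in masked form.

Step 6
Reactants: 8 2-[(2E)-5-[(2R,3R)-3-{[tert-butyl(dimethyl)silyl]oxymethyl}-2-methyloxiran-2-yl]-2-methylpent-2-en-1-yl]-1,3-dithiane
Product: 9 [(2R,3R)-3-[(3E)-5-(1,3-dithian-2-yl)-4-methylpent-3-en-1-yl]-3-methyloxiran-2-yl]methanol
Conditions: TBAF, THF, 0 °C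
Reagents that add atoms: none
Why: Fluoride-mediated desilylation; neither the epoxide nor the dithioacetal reacts under these conditions.

Step 7
Reactants: 9 [(2R,3R)-3-[(3E)-5-(1,3-dithian-2-yl)-4-methylpent-3-en-1-yl]-3-methyloxiran-2-yl]methanol
Product: 10 (2S,3R)-3-[(3E)-5-(1,3-dithian-2-yl)-4-methylpent-3-en-1-yl]-3-methyloxirane-2-carbaldehyde
Conditions: SO3·pyridine, DMSO, i-Pr2NEt, CH2Cl2, 0 °C
Reagents that add atoms: none
Why: Parikh–Doering oxidation (activated DMSO) of the primary epoxy alcohol; it does not oxidise the sulfur atoms, and the oxirane C–H next to the aldehyde is not epimerised by the amine base.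

Step 8
Reactants: 11 propargyl alcohol
Product: 13 (E)-3-iodo-2-methylprop-2-en-1-ol, via alkenylalane 12 (not isolated)
Conditions: Me3Al, Cp2ZrCl2 (cat.), CH2Cl2, 0 °C to rt; then I2, THF, −30 to 0 °C
Reagents that add atoms: trimethylaluminium, C[Al](C)C; iodine, II
Why: Zirconium-catalysed carboalumination (Negishi carboalumination) adds methyl and aluminium syn across the alkyne with methyl on the internal carbon, and iodinolysis with retention gives the E alkenyl iodide.

Step 9
Reactants: 13 (E)-3-iodo-2-methylprop-2-en-1-ol
Product: 14 triethyl{[(2E)-3-iodo-2-methylprop-2-en-1-yl]oxy}silane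
Conditions: TESCl, imidazole, CH2Cl2, 0 °C
Reagents that add atoms: chlorotriethylsilane, CC[Si](CC)(CC)Cl
Why: Silylation of a primary alcohol; the triethylsilyl group is chosen because it can later be removed beside a secondary tert-butyldimethylsilyl ether, and in the E isomer it cannot migrate from oxygen to the lithiated carbon.

Step 10
Reactants: 14 triethyl{[(2E)-3-iodo-2-methylprop-2-en-1-yl]oxy}silane; 10 (2S,3R)-3-[(3E)-5-(1,3-dithian-2-yl)-4-methylpent-3-en-1-yl]-3-methyloxirane-2-carbaldehyde
Product: 16 (2E)-1-[(2R,3R)-3-[(3E)-5-(1,3-dithian-2-yl)-4-methylpent-3-en-1-yl]-3-methyloxiran-2-yl]-3-methyl-4-(triethylsilyloxy)but-2-en-1-ol as both C6 epimers, via alkenyllithium 15 (not isolated)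
Conditions: 14, t-BuLi (2 equiv), Et2O, −78 °C; then 10, −78 °C
Reagents that add atoms: none
Why: Iodine–lithium exchange with retention of alkene geometry, then 1,2-addition of the alkenyllithium to the aldehyde; the epoxide and the dithiane C–H are inert at −78 °C, and no selectivity at C6 is needed because both epimers converge in step 11.

Step 11
Reactants: 16 (2E)-1-[(2R,3R)-3-[(3E)-5-(1,3-dithian-2-yl)-4-methylpent-3-en-1-yl]-3-methyloxiran-2-yl]-3-methyl-4-(triethylsilyloxy)but-2-en-1-ol as both C6 epimers
Product: 17 (2E)-1-[(2S,3R)-3-[(3E)-5-(1,3-dithian-2-yl)-4-methylpent-3-en-1-yl]-3-methyloxiran-2-yl]-3-methyl-4-(triethylsilyloxy)but-2-en-1-one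
Conditions: MnO2, CH2Cl2, rt
Reagents that add atoms: none
Why: MnO2 oxidation of a secondary allylic alcohol; both epimers give one enone, and the neutral heterogeneous oxidant spares the dithioacetal, the silyl ether and the epoxide.

Step 12
Reactants: 17 (2E)-1-[(2S,3R)-3-[(3E)-5-(1,3-dithian-2-yl)-4-methylpent-3-en-1-yl]-3-methyloxiran-2-yl]-3-methyl-4-(triethylsilyloxy)but-2-en-1-one
Product: 18 (1R,2E)-1-[(2R,3R)-3-[(3E)-5-(1,3-dithian-2-yl)-4-methylpent-3-en-1-yl]-3-methyloxiran-2-yl]-3-methyl-4-(triethylsilyloxy)but-2-en-1-ol
Conditions: Zn(BH4)2, Et2O, −30 °C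
Reagents that add atoms: none
Why: Chelation-controlled 1,2-reduction of an α,β-epoxy ketone: zinc bridges the carbonyl and oxirane oxygens and hydride enters from the face away from C4, which should give the anti (erythro) epoxy alcohol, that is (6R); this reagent reduces enones at the carbonyl group.

Step 13
Reactants: 18 (1R,2E)-1-[(2R,3R)-3-[(3E)-5-(1,3-dithian-2-yl)-4-methylpent-3-en-1-yl]-3-methyloxiran-2-yl]-3-methyl-4-(triethylsilyloxy)but-2-en-1-ol
Product: 19 2-[(2E)-5-[(2R,3R)-3-[(1R,2E)-1-(tert-butyldimethylsilyloxy)-3-methyl-4-(triethylsilyloxy)but-2-en-1-yl]-2-methyloxiran-2-yl]-2-methylpent-2-en-1-yl]-1,3-dithiane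
Conditions: TBSOTf, 2,6-lutidine, CH2Cl2, −78 °C
Reagents that add atoms: tert-butyldimethylsilyl triflate, CC(C)(C)[Si](C)(C)OS(=O)(=O)C(F)(F)F
Why: Silylation of a hindered secondary alcohol with a silyl triflate and a hindered base; at −78 °C the epoxide and the primary silyl ether are not touched.

Step 14
Reactants: 19 2-[(2E)-5-[(2R,3R)-3-[(1R,2E)-1-(tert-butyldimethylsilyloxy)-3-methyl-4-(triethylsilyloxy)but-2-en-1-yl]-2-methyloxiran-2-yl]-2-methylpent-2-en-1-yl]-1,3-dithiane
Product: 20 (2E,4R)-4-(tert-butyldimethylsilyloxy)-4-[(2R,3R)-3-[(3E)-5-(1,3-dithian-2-yl)-4-methylpent-3-en-1-yl]-3-methyloxiran-2-yl]-2-methylbut-2-en-1-ol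
Conditions: PPTS (cat.), MeOH/CH2Cl2, 0 °C
Reagents that add atoms: none
Why: Acid-catalysed methanolysis of a primary triethylsilyl ether is far faster than that of the hindered secondary tert-butyldimethylsilyl ether; the weak acid at 0 °C should be tolerated by the acyclic epoxide and the dithioacetal.

Step 15
Reactants: 20 (2E,4R)-4-(tert-butyldimethylsilyloxy)-4-[(2R,3R)-3-[(3E)-5-(1,3-dithian-2-yl)-4-methylpent-3-en-1-yl]-3-methyloxiran-2-yl]-2-methylbut-2-en-1-ol
Product: 21 2-[(2E)-5-[(2R,3R)-3-[(1R,2E)-4-bromo-1-(tert-butyldimethylsilyloxy)-3-methylbut-2-en-1-yl]-2-methyloxiran-2-yl]-2-methylpent-2-en-1-yl]-1,3-dithiane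
Conditions: CBr4, PPh3, CH2Cl2, −20 °C
Reagents that add atoms: carbon tetrabromide, BrC(Br)(Br)Br
Why: Appel reaction at the primary allylic alcohol; the electron-withdrawing C6 oxygen disfavours ionisation, so direct displacement without allylic transposition is expected, and the neutral conditions spare the dithioacetal and the epoxide.

Step 16
Reactants: 21 2-[(2E)-5-[(2R,3R)-3-[(1R,2E)-4-bromo-1-(tert-butyldimethylsilyloxy)-3-methylbut-2-en-1-yl]-2-methyloxiran-2-yl]-2-methylpent-2-en-1-yl]-1,3-dithiane
Product: 22 (3E)-6-[(2R,3R)-3-[(1R,2E)-4-bromo-1-(tert-butyldimethylsilyloxy)-3-methylbut-2-en-1-yl]-2-methyloxiran-2-yl]-3-methylhex-3-enal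
Conditions: PhI(O2CCF3)2, NaHCO3, MeCN/H2O (9:1), 0 °C, short reaction time; used at once
Reagents that add atoms: water, O
Why: Oxidative dethioacetalisation with a hypervalent iodine reagent: sulfur is oxidised and water adds to the thionium ion; the reaction is fast at 0 °C under bicarbonate buffer, so the epoxide, the allylic bromide and the silyl ether should survive and the β,γ-alkene should not move into conjugation.

Step 17
Reactants: 22 (3E)-6-[(2R,3R)-3-[(1R,2E)-4-bromo-1-(tert-butyldimethylsilyloxy)-3-methylbut-2-en-1-yl]-2-methyloxiran-2-yl]-3-methylhex-3-enal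
Product: 24 (1(10)E,4R,5R,6R,7S,8R)-6-(tert-butyldimethylsilyloxy)-4,5-epoxygermacra-1(10),11-dien-8-ol, via allylchromium dichloride 23 (not isolated)
Conditions: CrCl2 (excess), THF, rt, slow addition of 22 (final concentration about 0.003 M); aqueous work-up
Reagents that add atoms: none
Why: Two equivalents of CrCl2 (divalent chromium) reduce the C12–Br bond to the allylchromium 23 (trivalent chromium), a nucleophile too weakly basic to enolise the aldehyde or to open the epoxide. Through 1,3-metal shifts 23 settles as the isomer with chromium on C12 and C6 trans to it, whatever the geometry of the bromide, and it adds through its γ-carbon C7 to the C8 carbonyl in a six-membered chair with chromium bound to the carbonyl oxygen (Zimmerman–Traxler type). The closest known reaction is the intramolecular Nozaki–Hiyama (Barbier-type) allylation of ω-formyl allylic bromides, which has precedent for ten-membered germacrane and fourteen-membered cembrane rings. The ten-membered carbocycle closes in the 10-exo-trig mode by C7–C8 bond formation with the C8 oxygen left outside the ring; the E alkene and the trans epoxide stiffen the seven-atom tether, and slow addition at high dilution holds back the bimolecular pathway. C8 is set relative to C7 by the chair, in which the ring carbons C9 and C6 are both pseudo-equatorial, which gives the anti homoallylic alcohol, that is C8–OH and C7–isopropenyl trans on the ring. C7 is set by C6: in the reactive conformer C6–H lies in the plane of the allyl unit (least allylic strain against the C11 methyl group), the bulky silyloxy group points away from the forming bond and the oxirane-bearing tether lies on the face that carries the aldehyde, which leads to the (7S) centre of 24, the same spatial arrangement as C7 of 31. The step needs γ- over α-attack (α-attack would close a twelve-membered ring), which is the normal regiochemistry of substituted allylchromium reagents, and it needs the C6 oxygen to stay in place, which the poor leaving-group ability of a silyloxy group and the covalent carbon–chromium bond should secure.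

Step 18
Reactants: 24 (1(10)E,4R,5R,6R,7S,8R)-6-(tert-butyldimethylsilyloxy)-4,5-epoxygermacra-1(10),11-dien-8-ol
Product: 25 (1(10)E,4R,5R,6R,7S,8R)-6-(tert-butyldimethylsilyloxy)-4,5-epoxygermacr-1(10)-en-8-ol
Conditions: H2 (1 atm), RhCl(PPh3)3 (cat.), toluene, rt
Reagents that add atoms: none
Why: Homogeneous hydrogenation with RhCl(PPh3)3 is strongly sensitive to alkene substitution, so the 1,1-disubstituted isopropenyl group is reduced while the trisubstituted C1=C10 alkene and the epoxide remain; no stereocentre is formed.

Step 19
Reactants: 26 isovanillic acid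
Product: 28 3-(tert-butyldimethylsilyloxy)-4-methoxybenzoic acid, via bis-silyl derivative 27 (not isolated)
Conditions: TBSCl, imidazole, DMF, rt; then AcOH, THF/H2O, rt
Reagents that add atoms: tert-butyldimethylsilyl chloride, CC(C)(C)[Si](C)(C)Cl
Why: Silylation of the phenol and the acid, then selective hydrolysis of the much more labile silyl ester; the phenol ends up masked with the same group as O6.

Step 20
Reactants: 25 (1(10)E,4R,5R,6R,7S,8R)-6-(tert-butyldimethylsilyloxy)-4,5-epoxygermacr-1(10)-en-8-ol; 28 3-(tert-butyldimethylsilyloxy)-4-methoxybenzoic acid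
Product: 30 (1(10)E,4R,5R,6R,7S,8R)-6-(tert-butyldimethylsilyloxy)-4,5-epoxygermacr-1(10)-en-8-yl 3-(tert-butyldimethylsilyloxy)-4-methoxybenzoate, via mixed anhydride 29 (not isolated)
Conditions: 28, 2,4,6-trichlorobenzoyl chloride, Et3N, THF, rt; then 25, DMAP, toluene, rt to 40 °C
Reagents that add atoms: none
Why: Yamaguchi esterification: the mixed anhydride, activated by DMAP, acylates the hindered secondary C8 hydroxyl, the only free hydroxyl in 25; the basic medium is harmless to the epoxide.

Step 21
Reactants: 30 (1(10)E,4R,5R,6R,7S,8R)-6-(tert-butyldimethylsilyloxy)-4,5-epoxygermacr-1(10)-en-8-yl 3-(tert-butyldimethylsilyloxy)-4-methoxybenzoate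
Product: 31 (1(10)E,4R,5R,6R,7R,8R)-4,5-epoxy-6-hydroxygermacr-1(10)-en-8-yl 3-hydroxy-4-methoxybenzoate
Conditions: TBAF, AcOH (1:1), THF, 0 °C to rt
Reagents that add atoms: none
Why: Fluoride-mediated desilylation of the aryl silyl ether (fast) and of the hindered secondary silyl ether; acetic acid buffers the phenoxide and the C6 alkoxide, so acyl migration from O8 to O6, ester cleavage and epoxide opening should be held back, and no acid strong enough to trigger transannular cyclisation is present.

## Compound list

1 | geraniol | CC(C)=CCC/C(C)=C/CO | starting material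
2 | (2R,3R)-2,3-epoxygeraniol | CC(C)=CCC[C@@]1(C)O[C@@H]1CO | intermediate
3 | tert-butyl(dimethyl){[(2R,3R)-3-methyl-3-(4-methylpent-3-en-1-yl)oxiran-2-yl]methoxy}silane | CC(C)=CCC[C@@]1(C)O[C@@H]1CO[Si](C)(C)C(C)(C)C | intermediate
4 | (2E)-5-[(2R,3R)-3-{[tert-butyl(dimethyl)silyl]oxymethyl}-2-methyloxiran-2-yl]-2-methylpent-2-en-1-ol | OC/C(C)=C/CC[C@@]1(C)O[C@@H]1CO[Si](C)(C)C(C)(C)C | intermediate
5 | {[(2R,3R)-3-[(3E)-5-bromo-4-methylpent-3-en-1-yl]-3-methyloxiran-2-yl]methoxy}(tert-butyl)dimethylsilane | BrC/C(C)=C/CC[C@@]1(C)O[C@@H]1CO[Si](C)(C)C(C)(C)C | intermediate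
6 | 1,3-dithiane | C1CSCSC1 | starting material
7 | 2-lithio-1,3-dithiane (not isolated) | [Li]C1SCCCS1 | intermediate
8 | 2-[(2E)-5-[(2R,3R)-3-{[tert-butyl(dimethyl)silyl]oxymethyl}-2-methyloxiran-2-yl]-2-methylpent-2-en-1-yl]-1,3-dithiane | S1CCCSC1C/C(C)=C/CC[C@@]2(C)O[C@@H]2CO[Si](C)(C)C(C)(C)C | intermediate
9 | [(2R,3R)-3-[(3E)-5-(1,3-dithian-2-yl)-4-methylpent-3-en-1-yl]-3-methyloxiran-2-yl]methanol | S1CCCSC1C/C(C)=C/CC[C@@]2(C)O[C@@H]2CO | intermediate
10 | (2S,3R)-3-[(3E)-5-(1,3-dithian-2-yl)-4-methylpent-3-en-1-yl]-3-methyloxirane-2-carbaldehyde | S1CCCSC1C/C(C)=C/CC[C@@]2(C)O[C@@H]2C=O | intermediate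
11 | propargyl alcohol | C#CCO | starting material
12 | (E)-alkenylalane, dimethylaluminium on C7 and on oxygen (not isolated) | C[Al](C)/C=C(C)/CO[Al](C)C | intermediate
13 | (E)-3-iodo-2-methylprop-2-en-1-ol | OC/C(C)=C/I | intermediate
14 | triethyl{[(2E)-3-iodo-2-methylprop-2-en-1-yl]oxy}silane | CC[Si](CC)(CC)OC/C(C)=C/I | intermediate
15 | (E)-2-methyl-3-(triethylsilyloxy)prop-1-enyllithium (not isolated) | CC[Si](CC)(CC)OC/C(C)=C/[Li] | intermediate
16 | (2E)-1-[(2R,3R)-3-[(3E)-5-(1,3-dithian-2-yl)-4-methylpent-3-en-1-yl]-3-methyloxiran-2-yl]-3-methyl-4-(triethylsilyloxy)but-2-en-1-ol, both C6 epimers | S1CCCSC1C/C(C)=C/CC[C@@]2(C)O[C@@H]2C(O)/C=C(C)/CO[Si](CC)(CC)CC | intermediate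
17 | (2E)-1-[(2S,3R)-3-[(3E)-5-(1,3-dithian-2-yl)-4-methylpent-3-en-1-yl]-3-methyloxiran-2-yl]-3-methyl-4-(triethylsilyloxy)but-2-en-1-one | S1CCCSC1C/C(C)=C/CC[C@@]2(C)O[C@@H]2C(=O)/C=C(C)/CO[Si](CC)(CC)CC | intermediate
18 | (1R,2E)-1-[(2R,3R)-3-[(3E)-5-(1,3-dithian-2-yl)-4-methylpent-3-en-1-yl]-3-methyloxiran-2-yl]-3-methyl-4-(triethylsilyloxy)but-2-en-1-ol | S1CCCSC1C/C(C)=C/CC[C@@]2(C)O[C@@H]2[C@H](O)/C=C(C)/CO[Si](CC)(CC)CC | intermediate
19 | 2-[(2E)-5-[(2R,3R)-3-[(1R,2E)-1-(tert-butyldimethylsilyloxy)-3-methyl-4-(triethylsilyloxy)but-2-en-1-yl]-2-methyloxiran-2-yl]-2-methylpent-2-en-1-yl]-1,3-dithiane | S1CCCSC1C/C(C)=C/CC[C@@]2(C)O[C@@H]2[C@H](O[Si](C)(C)C(C)(C)C)/C=C(C)/CO[Si](CC)(CC)CC | intermediate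
20 | (2E,4R)-4-(tert-butyldimethylsilyloxy)-4-[(2R,3R)-3-[(3E)-5-(1,3-dithian-2-yl)-4-methylpent-3-en-1-yl]-3-methyloxiran-2-yl]-2-methylbut-2-en-1-ol | S1CCCSC1C/C(C)=C/CC[C@@]2(C)O[C@@H]2[C@H](O[Si](C)(C)C(C)(C)C)/C=C(C)/CO | intermediate
21 | 2-[(2E)-5-[(2R,3R)-3-[(1R,2E)-4-bromo-1-(tert-butyldimethylsilyloxy)-3-methylbut-2-en-1-yl]-2-methyloxiran-2-yl]-2-methylpent-2-en-1-yl]-1,3-dithiane | S1CCCSC1C/C(C)=C/CC[C@@]2(C)O[C@@H]2[C@H](O[Si](C)(C)C(C)(C)C)/C=C(C)/CBr | intermediate
22 | (3E)-6-[(2R,3R)-3-[(1R,2E)-4-bromo-1-(tert-butyldimethylsilyloxy)-3-methylbut-2-en-1-yl]-2-methyloxiran-2-yl]-3-methylhex-3-enal | O=CC/C(C)=C/CC[C@@]1(C)O[C@@H]1[C@H](O[Si](C)(C)C(C)(C)C)/C=C(C)/CBr | intermediate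
23 | allylchromium dichloride from 22, chromium on C12 (trivalent chromium; not isolated) | O=CC/C(C)=C/CC[C@@]1(C)O[C@@H]1[C@H](O[Si](C)(C)C(C)(C)C)/C=C(C)/C[Cr](Cl)Cl | intermediate
24 | (1(10)E,4R,5R,6R,7S,8R)-6-(tert-butyldimethylsilyloxy)-4,5-epoxygermacra-1(10),11-dien-8-ol | O[C@@H]1C/C(C)=C/CC[C@@]2(C)O[C@@H]2[C@H](O[Si](C)(C)C(C)(C)C)[C@H]1C(C)=C | intermediate
25 | (1(10)E,4R,5R,6R,7S,8R)-6-(tert-butyldimethylsilyloxy)-4,5-epoxygermacr-1(10)-en-8-ol | O[C@@H]1C/C(C)=C/CC[C@@]2(C)O[C@@H]2[C@H](O[Si](C)(C)C(C)(C)C)[C@H]1C(C)C | intermediate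
26 | isovanillic acid (3-hydroxy-4-methoxybenzoic acid) | COc1ccc(C(=O)O)cc1O | starting material
27 | tert-butyldimethylsilyl 3-(tert-butyldimethylsilyloxy)-4-methoxybenzoate (not isolated) | COc1ccc(C(=O)O[Si](C)(C)C(C)(C)C)cc1O[Si](C)(C)C(C)(C)C | intermediate
28 | 3-(tert-butyldimethylsilyloxy)-4-methoxybenzoic acid | COc1ccc(C(=O)O)cc1O[Si](C)(C)C(C)(C)C | intermediate
29 | 3-(tert-butyldimethylsilyloxy)-4-methoxybenzoic 2,4,6-trichlorobenzoic anhydride (not isolated) | COc1ccc(C(=O)OC(=O)c2c(Cl)cc(Cl)cc2Cl)cc1O[Si](C)(C)C(C)(C)C | intermediate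
30 | (1(10)E,4R,5R,6R,7S,8R)-6-(tert-butyldimethylsilyloxy)-4,5-epoxygermacr-1(10)-en-8-yl 3-(tert-butyldimethylsilyloxy)-4-methoxybenzoate | COc1ccc(C(=O)O[C@@H]2C/C(C)=C/CC[C@@]3(C)O[C@@H]3[C@H](O[Si](C)(C)C(C)(C)C)[C@H]2C(C)C)cc1O[Si](C)(C)C(C)(C)C | intermediate
31 | (1(10)E,4R,5R,6R,7R,8R)-4,5-epoxy-6-hydroxygermacr-1(10)-en-8-yl 3-hydroxy-4-methoxybenzoate | COc1ccc(C(=O)O[C@@H]2C/C(C)=C/CC[C@@]3(C)O[C@@H]3[C@H](O)[C@H]2C(C)C)cc1O | target

## Step count and least certain steps

Total step count: 21. Longest linear sequence: 18 steps (steps 1–7, 10–18, 20 and 21, from 1 to 31).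

Step 17 (key step). The most likely failure is intermolecular carbonyl addition outrunning ring closure, because the ten-membered ring is costly in entropy and transannular strain. Next in likelihood are 1,4-elimination of the C6 silyloxy group from the allylmetal and loss of the facial bias at C7. The fallback replaces the stoichiometric chromium reaction by a catalytic umpolung of a π-allylpalladium. It sets out from 20: acetylation (Ac2O, pyridine, DMAP) should give the allylic acetate F1. Dethioacetalisation as in step 16, to which an acetate is inert, should give the acetoxy aldehyde F2. Treatment with Pd(PPh3)4 (zerovalent palladium, catalytic) and InI (monovalent indium) in THF at high dilution should form an allylindium that adds through C7 in the same kind of cyclic transition state. The fallback returns to the route at 24.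

Step 16. The most likely failure is loss of the allylic bromide by solvolysis during the oxidation of sulfur; acid-induced opening of the epoxide and migration of the β,γ-alkene into conjugation are further risks. The fallback removes the incompatibility by reversing the order of events. It sets out from 20: dethioacetalisation under the same buffered conditions, with no halide present, should give the hydroxy aldehyde F3. A Corey–Kim bromination (NBS, Me2S, CH2Cl2, −20 °C) is selective for allylic alcohols and leaves aldehydes alone, and should rejoin the route at 22.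

Step 3. The most likely failure is incomplete conversion together with over-oxidation to the enal, and slow opening of the epoxide by acidic selenium species. The fallback replaces C–H oxidation by alkene cleavage and olefination. It sets out from 3: ozonolysis (O3, CH2Cl2, −78 °C; Me2S) should give the aldehyde F4. A Wittig reaction with the stabilised ylide ethyl 2-(triphenylphosphoranylidene)propanoate should give the E enoate F5. Reduction with DIBAL-H at −78 °C returns to the route at 4.

Step 12. The most likely failure is weak chelation control, which would erode the anti selectivity at C6; conjugate reduction or reductive opening of the oxirane could also compete. The fallback avoids the ketone and corrects the carbinol by inversion. It sets out from 16, whose epimers are separated; the anti epimer is 18 itself. The syn alcohol F6 is inverted by a Mitsunobu reaction (p-nitrobenzoic acid, DIAD, PPh3) to the p-nitrobenzoate F7, and brief methanolysis (K2CO3, MeOH, 0 °C) returns to the route at 18.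

Step 21. The most likely failure is acyl migration from O8 to the freed O6 during the slow cleavage of the hindered secondary silyl ether; ester cleavage and opening of the epoxide by the alkoxide are further risks. The fallback changes the protecting-group logic to a site-selective acylation. It sets out from 25: desilylation with TBAF before any ester is present should give the diol F8. Yamaguchi acylation with 28 should prefer the less hindered C8 hydroxyl, because the C6 hydroxyl lies between the oxirane carbon and the isopropyl-bearing C7, and should give the monoester F9. In F9 only the labile aryl silyl ether remains; it should fall to TBAF/AcOH at 0 °C within minutes, which returns to the route at 31.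

## Further compounds

F1 | step 17 | (2E,4R)-4-(tert-butyldimethylsilyloxy)-4-[(2R,3R)-3-[(3E)-5-(1,3-dithian-2-yl)-4-methylpent-3-en-1-yl]-3-methyloxiran-2-yl]-2-methylbut-2-en-1-yl acetate | S1CCCSC1C/C(C)=C/CC[C@@]2(C)O[C@@H]2[C@H](O[Si](C)(C)C(C)(C)C)/C=C(C)/COC(C)=O
F2 | step 17 | (2E,4R)-4-(tert-butyldimethylsilyloxy)-2-methyl-4-[(2R,3R)-3-methyl-3-[(3E)-4-methyl-6-oxohex-3-en-1-yl]oxiran-2-yl]but-2-en-1-yl acetate | O=CC/C(C)=C/CC[C@@]1(C)O[C@@H]1[C@H](O[Si](C)(C)C(C)(C)C)/C=C(C)/COC(C)=O
F3 | step 16 | (3E)-6-[(2R,3R)-3-[(1R,2E)-1-(tert-butyldimethylsilyloxy)-4-hydroxy-3-methylbut-2-en-1-yl]-2-methyloxiran-2-yl]-3-methylhex-3-enal | O=CC/C(C)=C/CC[C@@]1(C)O[C@@H]1[C@H](O[Si](C)(C)C(C)(C)C)/C=C(C)/CO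
F4 | step 3 | 3-[(2R,3R)-3-{[tert-butyl(dimethyl)silyl]oxymethyl}-2-methyloxiran-2-yl]propanal | O=CCC[C@@]1(C)O[C@@H]1CO[Si](C)(C)C(C)(C)C
F5 | step 3 | ethyl (2E)-5-[(2R,3R)-3-{[tert-butyl(dimethyl)silyl]oxymethyl}-2-methyloxiran-2-yl]-2-methylpent-2-enoate | CCOC(=O)/C(C)=C/CC[C@@]1(C)O[C@@H]1CO[Si](C)(C)C(C)(C)C
F6 | step 12 | (1S,2E)-1-[(2R,3R)-3-[(3E)-5-(1,3-dithian-2-yl)-4-methylpent-3-en-1-yl]-3-methyloxiran-2-yl]-3-methyl-4-(triethylsilyloxy)but-2-en-1-ol | S1CCCSC1C/C(C)=C/CC[C@@]2(C)O[C@@H]2[C@@H](O)/C=C(C)/CO[Si](CC)(CC)CC
F7 | step 12 | (1R,2E)-1-[(2R,3R)-3-[(3E)-5-(1,3-dithian-2-yl)-4-methylpent-3-en-1-yl]-3-methyloxiran-2-yl]-3-methyl-4-(triethylsilyloxy)but-2-en-1-yl 4-nitrobenzoate | S1CCCSC1C/C(C)=C/CC[C@@]2(C)O[C@@H]2[C@H](OC(=O)c3ccc(cc3)[N+](=O)[O-])/C=C(C)/CO[Si](CC)(CC)CC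
F8 | step 21 | (1(10)E,4R,5R,6R,7S,8R)-4,5-epoxygermacr-1(10)-ene-6,8-diol | O[C@@H]1C/C(C)=C/CC[C@@]2(C)O[C@@H]2[C@H](O)[C@H]1C(C)C
F9 | step 21 | (1(10)E,4R,5R,6R,7R,8R)-4,5-epoxy-6-hydroxygermacr-1(10)-en-8-yl 3-(tert-butyldimethylsilyloxy)-4-methoxybenzoate | COc1ccc(C(=O)O[C@@H]2C/C(C)=C/CC[C@@]3(C)O[C@@H]3[C@H](O)[C@H]2C(C)C)cc1O[Si](C)(C)C(C)(C)C
A1 | alternative 1 | all-equatorial 1-vinyl-2-isopropenylcyclohexanol with C6 p-methoxybenzyl ether, C7 isopropyl and C8 tert-butyldimethylsilyl ether (hydroxyl axial) | CC(C)(C)[Si](C)(C)O[C@@H]1C[C@](O)(C=C)[C@@H](C(C)=C)[C@H](OCc2ccc(OC)cc2)[C@H]1C(C)C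
A2 | alternative 1 | ten-membered E,E-dienyl C10 triflate with C6 p-methoxybenzyl ether and C8 tert-butyldimethylsilyl ether | CC(C)(C)[Si](C)(C)O[C@@H]1C/C(OS(=O)(=O)C(F)(F)F)=C/CC/C(C)=C/[C@H](OCc2ccc(OC)cc2)[C@H]1C(C)C
A3 | alternative 2 | (5E,9E)-3-(tert-butyldimethylsilyloxy)-10-iodo-5,9-dimethyl-2-(propan-2-yl)deca-5,9-dienal, configured at C7 and C8 as in A4 | I/C=C(C)/CC/C=C(C)/C[C@@H](O[Si](C)(C)C(C)(C)C)[C@@H](C=O)C(C)C
A4 | alternative 2 | 6-epi-8-O-tert-butyldimethylsilyl-germacra-1(10)E,4E-diene-6,8-diol | CC(C)(C)[Si](C)(C)O[C@@H]1C/C(C)=C/CC/C(C)=C/[C@@H](O)[C@H]1C(C)C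
A5 | alternative 3 | thirteen-membered all-E diallylic ether, oxygen between C6 and C12, with C8 tert-butyldimethylsilyl ether | CC(C)(C)[Si](C)(C)O[C@@H]1C/C(C)=C/CC/C(C)=C/COC/C(C)=C/1
A6 | alternative 3 | 8-O-tert-butyldimethylsilyl-germacra-1(10),4,11-trien-6-ol | CC(C)(C)[Si](C)(C)O[C@@H]1C/C(C)=C/CC/C(C)=C/[C@H](O)[C@H]1C(C)=C
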